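The seven-membered ring is opened on both sides of its C6–C7–C8 unit (azulene locants: C1 tertiary carbinol, C3a quaternary carbon, C5 carbinol, C6 methylidene carbon, C8 ester carbon, C8a ring-fusion CH). C5–C6 is the bond of a 2-methylene-1-ol, and C8–C8a is an aldol bond once C1 is a ketone. One flask therefore unites (3R)-2-bromo-3-methyl-3-(2-oxoethyl)cyclopentanone with 3-bromobut-3-enal. CrCl2 forms the chromium enolate for a Reformatsky aldol (C8–C8a); catalytic NiCl2 then activates the alkenyl bromide for a 7-exo Nozaki–Hiyama–Kishi closure (C5–C6). The annulation sets C5, C8 and C8a; isopropyl addition and esterification complete the synthesis.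

Key step: step 6

Remark: bicyclic compounds carry azulene locants; 3-bromobut-3-en-1-ol and 4-{[tert-butyl(dimethyl)silyl]oxy}benzoic acid are taken to be catalogue compounds.

Step 1
Reactants: 1 3-bromobut-3-en-1-ol
Product: 2 3-bromobut-3-enal
Conditions: Dess–Martin periodinane, CH2Cl2, 0 °C; used at once as a solution
Reagents that add atoms: none
Why: Dess–Martin oxidation converts the primary alcohol to the aldehyde under near-neutral conditions that should leave the bromoalkene untouched and limit migration of the β,γ-double bond into conjugation, and no stereocenter is formed.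

Step 2
Reactants: 3 3-ethoxycyclopent-2-en-1-one
Product: 5 3-(prop-2-en-1-yl)cyclopent-2-en-1-one, via allyl carbinol 4 (not isolated)
Conditions: allylmagnesium bromide, THF, −78 → 0 °C; then 1 M HCl, 0 °C
Reagents that add atoms: allylmagnesium bromide (C=CC[Mg]Br); water (O)
Why: Grignard 1,2-addition to the vinylogous ester followed by acid-promoted loss of water and hydrolysis of the enol ether (Stork–Danheiser transposition) should give the 3-substituted enone, and no stereocenter is formed.

Step 3
Reactants: 5 3-(prop-2-en-1-yl)cyclopent-2-en-1-one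
Product: 7 trimethyl{[(3R)-3-methyl-3-(prop-2-en-1-yl)cyclopent-1-en-1-yl]oxy}silane, via aluminium enolate 6 (not isolated)
Conditions: AlMe3, copper thiophene-2-carboxylate (CuO2CC4H3S, 2 mol %), chiral O,O′-(1,1′-binaphthalene-2,2′-diyl) N,N-bis(1-phenylethyl)phosphoramidite (4 mol %), Et2O, −30 °C; then Me3SiOTf, −30 → 0 °C
Reagents that add atoms: trimethylaluminium (C[Al](C)C); trimethylsilyl trifluoromethanesulfonate (C[Si](C)(C)OS(=O)(=O)C(F)(F)F)
Why: Copper-catalysed asymmetric conjugate addition of AlMe3 to the β-substituted cyclopentenone builds the quaternary centre, whose (R) configuration is set by the ligand enantiomer chosen for that sense, and O-silylation of the aluminium enolate fixes the enol double bond on the side of the new quaternary carbon.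

Step 4
Reactants: 7 trimethyl{[(3R)-3-methyl-3-(prop-2-en-1-yl)cyclopent-1-en-1-yl]oxy}silane
Product: 8 (3R)-2-bromo-3-methyl-3-(prop-2-en-1-yl)cyclopentan-1-one (both C2 epimers)
Conditions: N-bromosuccinimide, THF, −78 °C
Reagents that add atoms: N-bromosuccinimide (O=C1CCC(=O)N1Br)
Why: Electrophilic α-bromination of the silyl enol ether should place bromine only at C2, between the carbonyl group and the quaternary carbon, and the configuration of this CHBr centre is of no consequence because it is erased in step 6.

Step 5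
Reactants: 8 (3R)-2-bromo-3-methyl-3-(prop-2-en-1-yl)cyclopentan-1-one
Product: 9 [(1R)-2-bromo-1-methyl-3-oxocyclopentyl]acetaldehyde (both C2 epimers)
Conditions: O3, pyridine, CH2Cl2, −78 °C; used at once
Reagents that add atoms: ozone ([O-][O+]=O)
Why: Ozonolysis of the monosubstituted alkene in the presence of pyridine should give the aldehyde directly, without a reducing agent that could attack the α-bromo ketone, and no stereocenter is formed.

Step 6
Reactants: 9 [(1R)-2-bromo-1-methyl-3-oxocyclopentyl]acetaldehyde; 2 3-bromobut-3-enal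
Product: 11 (3aR,5S,8S,8aS)-5,8-dihydroxy-3a-methyl-6-methylideneoctahydroazulen-1(2H)-one, via chromium aldolate 10 (not isolated)
Conditions: CrCl2 (6 equiv), 2 (1.3 equiv), THF/DMF, 0 °C, slow addition of 9; then dilution, NiCl2 (2 mol %), 25 °C
Reagents that add atoms: none
Why: CrCl2 reduces the C–Br bond of 9 to a chromium enolate fixed on the hindered side of the ketone, which adds to aldehyde 2 (C8–C8a bond); the trivalent chromium aldolate 10 can hold its own aldehyde as a six-membered lactolate until NiCl2 is added, whereupon the alkenyl bromide passes through nickel to chromium and the alkenylchromium adds to the aldehyde (C5–C6 bond). The closest known reaction types are the chromium Reformatsky aldol of α-bromo ketones and the intramolecular Nozaki–Hiyama–Kishi cyclisation, run here one after the other in one flask. The first bond is formed between the two fragments and the seven-membered ring is then closed in the 7-exo-trig mode. C8a is set by approach of 2 to the enolate face that carries the methyl group of the neighbouring quaternary carbon, away from the longer oxoethyl arm, which leads to the trans ring fusion; C8 is set by the chair transition state of the (E)-configured cyclic enolate, which gives the anti aldol; C5 is set in the ring closure, where the aldehyde oxygen with its chromium should sit pseudo-equatorial, away from the angular methyl group and cis to the C8 oxygen. The step needs cross-aldol over self-aldol and cyclisation over oligomerisation: slow addition of 9 into an excess of 2 keeps the enolate dilute, the alkenyl bromide is inert to CrCl2 until nickel is present, and dilution before the nickel is added favours ring closure.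

Step 7
Reactants: 11 (3aR,5S,8S,8aS)-5,8-dihydroxy-3a-methyl-6-methylideneoctahydroazulen-1(2H)-one
Product: 12 (3aR,5S,8S,8aS)-5-{[tert-butyl(dimethyl)silyl]oxy}-8-hydroxy-3a-methyl-6-methylideneoctahydroazulen-1(2H)-one
Conditions: tert-butyldimethylsilyl chloride (1.05 equiv), imidazole, DMF, 0 °C
Reagents that add atoms: tert-butyldimethylsilyl chloride (CC(C)(C)[Si](C)(C)Cl)
Why: Silyl ether formation should take place at the allylic C5 hydroxyl, because the C8 hydroxyl is flanked by the ring-fusion carbon and hydrogen-bonded to the C1 ketone, and no stereocenter is formed.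

Step 8
Reactants: 12 (3aR,5S,8S,8aS)-5-{[tert-butyl(dimethyl)silyl]oxy}-8-hydroxy-3a-methyl-6-methylideneoctahydroazulen-1(2H)-one
Product: 13 (1R,3aR,5S,8S,8aS)-5-{[tert-butyl(dimethyl)silyl]oxy}-3a-methyl-6-methylidene-1-(propan-2-yl)decahydroazulene-1,8-diol
Conditions: isopropylmagnesium chloride (3 equiv), CeCl3, THF, −78 → −20 °C
Reagents that add atoms: isopropylmagnesium chloride (CC(C)[Mg]Cl)
Why: Organocerium 1,2-addition to the ketone suppresses enolisation and β-hydride reduction, and the isopropyl group should enter the cyclopentanone from the face of H-8a, opposite the C8a–C8 bond and the angular methyl group, so that the new C1 hydroxyl ends cis to C8.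

Step 9
Reactants: 13 (1R,3aR,5S,8S,8aS)-5-{[tert-butyl(dimethyl)silyl]oxy}-3a-methyl-6-methylidene-1-(propan-2-yl)decahydroazulene-1,8-diol; 14 4-{[tert-butyl(dimethyl)silyl]oxy}benzoic acid
Product: 15 (1R,3aR,5S,8S,8aS)-5-{[tert-butyl(dimethyl)silyl]oxy}-1-hydroxy-3a-methyl-6-methylidene-1-(propan-2-yl)decahydroazulen-8-yl 4-{[tert-butyl(dimethyl)silyl]oxy}benzoate
Conditions: N,N′-dicyclohexylcarbodiimide, 4-(dimethylamino)pyridine, CH2Cl2, 25 °C
Reagents that add atoms: none
Why: Steglich esterification should acylate the secondary C8 hydroxyl only, because the tertiary C1 hydroxyl is too hindered to react, and no stereocenter is touched.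

Step 10
Reactants: 15 (1R,3aR,5S,8S,8aS)-5-{[tert-butyl(dimethyl)silyl]oxy}-1-hydroxy-3a-methyl-6-methylidene-1-(propan-2-yl)decahydroazulen-8-yl 4-{[tert-butyl(dimethyl)silyl]oxy}benzoate
Product: 16 ferugin, (1R,3aR,5S,8S,8aS)-1,5-dihydroxy-3a-methyl-6-methylidene-1-(propan-2-yl)decahydroazulen-8-yl 4-hydroxybenzoate
Conditions: HF·pyridine, pyridine, THF, 0 → 25 °C
Reagents that add atoms: none
Why: Fluoride-mediated desilylation under the mildly acidic conditions of HF·pyridine should remove the alkyl and the aryl silyl ether while leaving the ester in place and avoiding acyl migration from O8 to O5.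

Compound list
1 | 3-bromobut-3-en-1-ol | C=C(Br)CCO | starting material
2 | 3-bromobut-3-enal | C=C(Br)CC=O | intermediate
3 | 3-ethoxycyclopent-2-en-1-one | CCOC1=CC(=O)CC1 | starting material
4 | 3-ethoxy-1-(prop-2-en-1-yl)cyclopent-2-en-1-ol (racemic, formed as its magnesium alkoxide) | C=CCC1(O)C=C(OCC)CC1 | intermediate
5 | 3-(prop-2-en-1-yl)cyclopent-2-en-1-one | C=CCC1=CC(=O)CC1 | intermediate
6 | dimethylaluminium (3R)-3-methyl-3-(prop-2-en-1-yl)cyclopent-1-en-1-olate | C=CC[C@@]1(C)CCC(O[Al](C)C)=C1 | intermediate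
7 | trimethyl{[(3R)-3-methyl-3-(prop-2-en-1-yl)cyclopent-1-en-1-yl]oxy}silane | C=CC[C@@]1(C)CCC(O[Si](C)(C)C)=C1 | intermediate
8 | (3R)-2-bromo-3-methyl-3-(prop-2-en-1-yl)cyclopentan-1-one (both C2 epimers) | BrC1[C@](C)(CCC1=O)CC=C | intermediate
9 | [(1R)-2-bromo-1-methyl-3-oxocyclopentyl]acetaldehyde (both C2 epimers) | BrC1[C@](C)(CCC1=O)CC=O | intermediate
10 | {(1R,2S)-2-[(1S)-3-bromo-1-hydroxybut-3-en-1-yl]-1-methyl-3-oxocyclopentyl}acetaldehyde (present as its chromium aldolate) | C=C(Br)C[C@H](O)[C@@H]1[C@](C)(CCC1=O)CC=O | intermediate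
11 | (3aR,5S,8S,8aS)-5,8-dihydroxy-3a-methyl-6-methylideneoctahydroazulen-1(2H)-one | C=C1C[C@H](O)[C@@H]2[C@](C)(CCC2=O)C[C@@H]1O | intermediate
12 | (3aR,5S,8S,8aS)-5-{[tert-butyl(dimethyl)silyl]oxy}-8-hydroxy-3a-methyl-6-methylideneoctahydroazulen-1(2H)-one | C=C1C[C@H](O)[C@@H]2[C@](C)(CCC2=O)C[C@@H]1O[Si](C)(C)C(C)(C)C | intermediate
13 | (1R,3aR,5S,8S,8aS)-5-{[tert-butyl(dimethyl)silyl]oxy}-3a-methyl-6-methylidene-1-(propan-2-yl)decahydroazulene-1,8-diol | C=C1C[C@H](O)[C@@H]2[C@](C)(CC[C@@]2(O)C(C)C)C[C@@H]1O[Si](C)(C)C(C)(C)C | intermediate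
14 | 4-{[tert-butyl(dimethyl)silyl]oxy}benzoic acid | CC(C)(C)[Si](C)(C)Oc1ccc(C(=O)O)cc1 | starting material
15 | (1R,3aR,5S,8S,8aS)-5-{[tert-butyl(dimethyl)silyl]oxy}-1-hydroxy-3a-methyl-6-methylidene-1-(propan-2-yl)decahydroazulen-8-yl 4-{[tert-butyl(dimethyl)silyl]oxy}benzoate | C=C1C[C@H](OC(=O)c2ccc(O[Si](C)(C)C(C)(C)C)cc2)[C@@H]2[C@](C)(CC[C@@]2(O)C(C)C)C[C@@H]1O[Si](C)(C)C(C)(C)C | intermediate
16 | ferugin, (1R,3aR,5S,8S,8aS)-1,5-dihydroxy-3a-methyl-6-methylidene-1-(propan-2-yl)decahydroazulen-8-yl 4-hydroxybenzoate | C=C1C[C@H](OC(=O)c2ccc(O)cc2)[C@@H]2[C@](C)(CC[C@@]2(O)C(C)C)C[C@@H]1O | target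

Total step count: 10 steps. Longest linear sequence: 9 steps (steps 2 to 10, from 3 to 16).

Steps most likely to fail

Step 6. The chromium enolate may condense with the aldehyde of a second molecule of 9 instead of with 2, the aldehyde may approach the wrong enolate face, or the alkenylchromium may oligomerise instead of closing the seven-membered ring. The fallback sets out from 7 and comes back at 11, and makes the two bonds in separate flasks. Silyl enol ether 7 is cleaved with MeLi to the lithium enolate, which is added to 2 at −78 °C and should give the anti aldol adduct F1 through a closed transition state. Triethylsilyl chloride and imidazole give the silyl ether F2. Pyridine-buffered ozonolysis of the allyl group, which is more electron-rich than the bromoalkene, gives the aldehyde F3. CrCl2 with catalytic NiCl2 in DMF at high dilution then closes the ring to the 8-silyloxy hydroazulenone F4, and HF·pyridine removes the triethylsilyl group to give 11.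

Step 8. The hindered, enolisable ketone may be deprotonated with epimerisation at C8a, reduced by β-hydride transfer, cleaved by retro-aldol reaction of the C8 alkoxide, or attacked from the wrong face. The fallback sets out from 12 and comes back at 13. The C8 hydroxyl is capped with Et3SiOTf and 2,6-lutidine to give the bis-silyl ketone F5. Isopropenylmagnesium bromide with CeCl3, a smaller sp2 nucleophile without β-hydrogen, should give the tertiary allylic alcohol F6. Hydroxyl-directed hydrogenation with [Rh(nbd)(dppb)]BF4 and H2 should reduce only the isopropenyl group next to the free hydroxyl and give the isopropyl carbinol F7, because the methylidene group has no free hydroxyl nearby. Acetic acid in aqueous THF then removes the secondary triethylsilyl ether in the presence of the tert-butyldimethylsilyl ether and gives 13.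

Step 7. Silylation may occur at both hydroxyls or at O8. The fallback sets out from 11 and comes back at 13, and moves the differentiation to the triol, where the C8 hydroxyl is shielded by the fully substituted C1 carbinol next to it. Both hydroxyls are silylated with Et3SiOTf and 2,6-lutidine to give the bis-silyl ketone F8. Isopropylmagnesium chloride with CeCl3 gives the tertiary alcohol F9, and HF·pyridine gives the triol F10. tert-Butyldimethylsilyl chloride and imidazole then silylate the allylic C5 hydroxyl and give 13.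

Further compounds
F1 | step 6 | (2S,3R)-2-[(1S)-3-bromo-1-hydroxybut-3-en-1-yl]-3-methyl-3-(prop-2-en-1-yl)cyclopentan-1-one | C=C(Br)C[C@H](O)[C@@H]1[C@](C)(CCC1=O)CC=C
F2 | step 6 | (2S,3R)-2-{(1S)-3-bromo-1-[(triethylsilyl)oxy]but-3-en-1-yl}-3-methyl-3-(prop-2-en-1-yl)cyclopentan-1-one | C=C(Br)C[C@H](O[Si](CC)(CC)CC)[C@@H]1[C@](C)(CCC1=O)CC=C
F3 | step 6 | {(1R,2S)-2-{(1S)-3-bromo-1-[(triethylsilyl)oxy]but-3-en-1-yl}-1-methyl-3-oxocyclopentyl}acetaldehyde | C=C(Br)C[C@H](O[Si](CC)(CC)CC)[C@@H]1[C@](C)(CCC1=O)CC=O
F4 | step 6 | (3aR,5S,8S,8aS)-5-hydroxy-3a-methyl-6-methylidene-8-[(triethylsilyl)oxy]octahydroazulen-1(2H)-one | C=C1C[C@H](O[Si](CC)(CC)CC)[C@@H]2[C@](C)(CCC2=O)C[C@@H]1O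
F5 | step 8 | (3aR,5S,8S,8aS)-5-{[tert-butyl(dimethyl)silyl]oxy}-3a-methyl-6-methylidene-8-[(triethylsilyl)oxy]octahydroazulen-1(2H)-one | C=C1C[C@H](O[Si](CC)(CC)CC)[C@@H]2[C@](C)(CCC2=O)C[C@@H]1O[Si](C)(C)C(C)(C)C
F6 | step 8 | (1S,3aR,5S,8S,8aS)-5-{[tert-butyl(dimethyl)silyl]oxy}-3a-methyl-6-methylidene-1-(prop-1-en-2-yl)-8-[(triethylsilyl)oxy]decahydroazulen-1-ol | C=C1C[C@H](O[Si](CC)(CC)CC)[C@@H]2[C@](C)(CC[C@@]2(O)C(C)=C)C[C@@H]1O[Si](C)(C)C(C)(C)C
F7 | step 8 | (1R,3aR,5S,8S,8aS)-5-{[tert-butyl(dimethyl)silyl]oxy}-3a-methyl-6-methylidene-1-(propan-2-yl)-8-[(triethylsilyl)oxy]decahydroazulen-1-ol | C=C1C[C@H](O[Si](CC)(CC)CC)[C@@H]2[C@](C)(CC[C@@]2(O)C(C)C)C[C@@H]1O[Si](C)(C)C(C)(C)C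
F8 | step 7 | (3aR,5S,8S,8aS)-3a-methyl-6-methylidene-5,8-bis[(triethylsilyl)oxy]octahydroazulen-1(2H)-one | C=C1C[C@H](O[Si](CC)(CC)CC)[C@@H]2[C@](C)(CCC2=O)C[C@@H]1O[Si](CC)(CC)CC
F9 | step 7 | (1R,3aR,5S,8S,8aS)-3a-methyl-6-methylidene-1-(propan-2-yl)-5,8-bis[(triethylsilyl)oxy]decahydroazulen-1-ol | C=C1C[C@H](O[Si](CC)(CC)CC)[C@@H]2[C@](C)(CC[C@@]2(O)C(C)C)C[C@@H]1O[Si](CC)(CC)CC
F10 | step 7 | (1R,3aR,5S,8S,8aS)-3a-methyl-6-methylidene-1-(propan-2-yl)decahydroazulene-1,5,8-triol | C=C1C[C@H](O)[C@@H]2[C@](C)(CC[C@@]2(O)C(C)C)C[C@@H]1O
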